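I began with the loss.

| setting | zeta | beta | epsilon | gamma | north-west | east | north |
|---|---|---|---|---|---|---|---|
| starting material | 0.14 M | 0.14 M | 0.14 M | 0.14 M | 0.14 M | 0.14 M | 0.14 M (fed, over 8.0 h) |
| coupling partner | 0.147 M | 0.147 M | 0.147 M | 0.22 M | 0.147 M | 0.147 M (fed, over 8.0 h) | 0.147 M |
| capture agent | 7 mM | 3.5 mM | 5.2 mM | 7 mM | 7.00 mM | 7.00 mM | 7.00 mM |
| remark | run made earlier | run made earlier | run made earlier | run made earlier | everything together at the start | all else is in the flask from the start; the feed brings no volume worth counting | all else is in the flask from the start; the feed brings no volume worth counting |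
| time |  |  |  |  | 40 h | 40 h | 40 h |

| run | time / h | target / % |
|---|---|---|
| zeta | 3.00 | 78.1 |
| zeta | 5.00 | 89.4 |
| zeta | 8.00 | 93.8 |
| zeta | 15.0 | 95.7 |
| zeta | 25.0 | 96.7 |
| zeta | 40.0 | 96.4 |
| beta | 2.50 | 72.8 |
| beta | 8.00 | 94.9 |
| beta | 15.0 | 97.7 |
| beta | 20.0 | 97.9 |
| beta | 30.0 | 98.3 |
| beta | 40.0 | 98.9 |
| epsilon | 3.00 | 78.7 |
| epsilon | 5.00 | 90.3 |
| epsilon | 8.00 | 94.6 |
| epsilon | 15.0 | 96.8 |
| epsilon | 25.0 | 97.9 |
| epsilon | 40.0 | 97.8 |
| gamma | 4.00 | 93.5 |
| gamma | 10.0 | 97.0 |
| gamma | 20.0 | 96.5 |
| gamma | 30.0 | 97.2 |
| gamma | 40.0 | 96.9 |

(each reading ± 0.3 percentage points)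

- the flask with the highest amount of target, in percent of the starting material charged ("all alike" if they lie within 1.5 percentage points) (north-west / east / north / all alike)
- final target, as a percentage of the starting material charged, in north-west
- final target, as a percentage of the starting material charged, in east
- final target, as a percentage of the starting material charged, in north



At 40.0 h the zeta run read 96.4% and the beta run, with 3.5 mM of capture agent, 98.9%, so the shortfall grew with [capture agent]. The gamma run, with [coupling partner] at 0.22 M, read 93.5% at 4.00 h, higher than zeta at 5.00 h, yet it ended 0.5 percentage points from zeta against a scatter of 0.3 points. I therefore took the loss as paid per unit of target formed, with the pace of coupling left out.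

Counting starting material lost mole for mole against capture agent, the last readings of the zeta, beta, epsilon and gamma runs together gave a share of 61.7% of the capture agent spent. From that reading I reckoned the trapping ratio s, the rate of loss over the rate of target formation per unit of [capture agent], as 7.11 M⁻¹.

At 7.00 mM the loss began at 4.98% of the rate of target formation, and by the end, in my reckoning, spending capture agent had slowed it by a factor of 2.61. The accumulated loss left target at 96.9% of the starting material charged. Each feed ended with 32.0 h still to run, longer than the 15.0 h zeta took to reach 95.7%, so I expected 96.9% in north-west, east and north alike.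

The forecast differed: north highest, with 96.6% in north-west, 95% in east and 97.3% in north, on the ground “East keeps partner scarce while starting material sits with capture agent”.

North-west gave 96.9%, east 96.8% and north 96.8%: all alike.

    starting material + coupling partner → open intermediate (k = 18.5 M⁻¹ h⁻¹)
    open intermediate → target (k = 0.994 h⁻¹)
    open intermediate + capture agent → trapped intermediate (k = 7.09 M⁻¹ h⁻¹)

In east at 4.48 h the open intermediate turned into target 29 times as fast as it was trapped, a selectivity factor in favour of target. The ratio s puts that factor at 20.1 at the charged [capture agent] and 41.9 at the 47.9% of its charge left in east at 8.00 h, and the factor in east lies between them. In a neighbour of east, the same flask with 0.24 M of starting material, coupling partner was the limiting reagent, standing at 0% at 40.0 h with target at 59.4%. For that turnover s gave 1.86% of trapped intermediate, in percent of the starting material charged, and that neighbour held 1.86%.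

The numbers in the tables come from a simulation with constants of no real substance.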